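**Retrosynthetic overview**
1. GA50 ⇐ 3-oxo-19,10-lactone 29: the 2β-OH (enolate hydroxylation), the 3β-OH (bulky hydride) and the free 7-acid come last.
2. Key disconnection: C4–C5 and C10–O of 29 are made together by a Mn(OAc)3 oxidative radical 6-endo cyclisation/cation lactonisation of cyclopentene β-keto ester 28 (ring A and the lactone in one step).
3. 28 ⇐ vinyl triflate 21 (Negishi coupling, then Claisen condensation for C-1 to C-4) ⇐ enone 17, by conjugate addition of a carboxyl-anion equivalent to C-6 with enolate triflation.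
4. 17 ⇐ trione 13 ⇐ Diels–Alder reaction (ring C) of resolved acetoxy enone 7 with silyloxydiene 9, then gold-catalysed enol ether/alkyne cyclisation (ring D).
5. Ring order: B (Piancatelli, from furfural) → C → D → A + lactone.

Assumption: the given SMILES is taken as the structure to be made (hydroxyl on C-12, 12R, equatorial on ring C); gibberellane numbering is carried back to every intermediate and β means the face of H-5, H-9 and C-18 (TBS = tert-butyldimethylsilyl, Tf = CF3SO2).

**Route**

Step 1
Reactants: 1 furfural; 2 propargyl bromide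
Product: 4 (±)-1-(furan-2-yl)but-3-yn-1-ol, via allenylzinc bromide 3 (not isolated)
Conditions: Zn dust, THF/sat. aq. NH4Cl (1:1), 0 °C → rt
Reagents that add atoms: none
Why: Barbier-type propargylation, in which allenylzinc bromide formed in situ adds SE2′ to the aldehyde to give the homopropargylic alcohol; the racemic carbinol centre is erased in step 2.

Step 2
Reactants: 4 (±)-1-(furan-2-yl)but-3-yn-1-ol
Product: 6 (±)-4-hydroxy-2-(prop-2-yn-1-yl)cyclopent-2-en-1-one, via trans-4-hydroxy-5-propargylcyclopentenone 5 (not isolated)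
Conditions: ZnCl2 (cat.), H2O/acetone, reflux; then phosphate buffer to pH 8, 60 °C
Reagents that add atoms: water, O
Why: Piancatelli rearrangement (furyl cation, capture of water, 4π-conrotatory ring closure) gives the trans-4-hydroxy-5-alkyl enone, which the mildly basic buffer isomerises to the more stable 2-alkyl-4-hydroxy enone, still racemic.

Step 3
Reactants: 6 (±)-4-hydroxy-2-(prop-2-yn-1-yl)cyclopent-2-en-1-one
Product: 7 (R)-4-acetoxy-2-(prop-2-yn-1-yl)cyclopent-2-en-1-one
Conditions: Burkholderia cepacia lipase (lipase PS), vinyl acetate (3 equiv), MTBE, 30 °C, stopped near 50 % conversion; (S)-6 removed by chromatography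
Reagents that add atoms: vinyl acetate, C=COC(C)=O
Why: Lipase-catalysed kinetic resolution by transesterification, in which the (R)-alcohol of 2-alkyl-4-hydroxycyclopentenones is acylated selectively, so the C-10 centre that steers all later stereochemistry is obtained enantiopure.

Step 4
Reactants: 8 methyl vinyl ketone
Product: 9 2-(tert-butyldimethylsilyloxy)buta-1,3-diene
Conditions: TBSOTf, Et3N, Et2O, 0 °C
Reagents that add atoms: TBSOTf, CC(C)(C)[Si](C)(C)OS(=O)(=O)C(F)(F)F
Why: Soft enolisation and O-silylation of the enone gives the 2-silyloxydiene (silyl dienol ether formation).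

Step 5
Reactants: 7 (R)-4-acetoxy-2-(prop-2-yn-1-yl)cyclopent-2-en-1-one; 9 2-(tert-butyldimethylsilyloxy)buta-1,3-diene
Product: 10 cis-fused rings B/C adduct (10β-acetoxy-8-propargyl-12-TBS-oxy-12-en-6-one; H-9β)
Conditions: Tf2NH (5 mol %), CH2Cl2, −78 °C → −40 °C
Reagents that add atoms: none
Why: Diels–Alder reaction catalysed by TBSNTf2 formed in situ, in which only the C-6 ketone activates the alkene so that diene terminus C-11 bonds to β-carbon C-9 (oxygen ends on C-12), and the diene adds suprafacially and anti to the 10-acetoxy group, which sets C-8 and C-9 (H-9 cis to the propargyl arm) in the required absolute sense.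

Step 6
Reactants: 10 cis-fused rings B/C adduct
Product: 11 tricyclic keto acetate (rings B/C/D; 10β-acetoxy-16-methylene-6,12-dione)
Conditions: (Ph3P)AuCl (5 mol %), AgBF4 (5 mol %), CH2Cl2/MeOH (10:1), rt
Reagents that add atoms: none
Why: Gold-catalysed 5-exo-dig carbocyclisation of the silyl enol ether onto the terminal alkyne (Conia-ene type, Toste) closes ring D through C13–C16 and leaves the exocyclic methylene and the C-12 ketone; C-13 is fixed by the bridge geometry.

Step 7
Reactants: 11 tricyclic keto acetate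
Product: 12 10β-hydroxy-6,12-dione
Conditions: Burkholderia cepacia lipase, pH 7 phosphate buffer/acetone (9:1), 30 °C
Reagents that add atoms: none
Why: Enzymatic ester hydrolysis at neutral pH removes the acetate without the E1cB elimination that basic methanolysis of a β-acetoxy ketone would cause.

Step 8
Reactants: 12 10β-hydroxy-6,12-dione
Product: 13 6,10,12-trione (ring B 1,3-dione, mostly enolised)
Conditions: Dess–Martin periodinane, CH2Cl2, 0 °C → rt
Reagents that add atoms: none
Why: Dess–Martin oxidation of the β-hydroxy ketone gives the cyclopentane-1,3-dione once the C-10 stereocentre has done its directing job.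

Step 9
Reactants: 13 6,10,12-trione
Product: 14 (12R)-12-hydroxy-6,10-dione
Conditions: Li (6 equiv), NH3(l)/THF, t-BuOH (2 equiv), −78 °C; then solid NH4Cl
Reagents that add atoms: none
Why: Dissolving-metal ketone reduction, in which the acidic 1,3-dione is shielded as its lithium enolate while the C-12 ketone is reduced under thermodynamic control to the equatorial (12R) alcohol, the axial epimer being syn-diaxial to C-10.

Step 10
Reactants: 14 (12R)-12-hydroxy-6,10-dione
Product: 15 12-O-TBS 10-(TBS-oxy)-5(10)-en-6-one (vinylogous silyl ester)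
Conditions: TBSOTf (2.2 equiv), Et3N (3 equiv), CH2Cl2, −78 °C → 0 °C
Reagents that add atoms: TBSOTf, CC(C)(C)[Si](C)(C)OS(=O)(=O)C(F)(F)F
Why: Silylation of the alcohol and O-silylation of the enolised dione at the less hindered oxygen (on C-10, away from quaternary C-8) gives the vinylogous silyl ester with the free carbonyl at C-6.

Step 11
Reactants: 15 vinylogous silyl ester
Product: 17 12-O-TBS 5-en-10-one (ring B enone), via hydroxy silyl enol ether 16 (not isolated)
Conditions: i-Bu2AlH (1.2 equiv), CH2Cl2, −78 °C; then 1 M aq. HCl/THF, 0 °C → rt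
Reagents that add atoms: none
Why: Stork–Danheiser 1,3-carbonyl transposition, in which 1,2-reduction of the vinylogous ester carbonyl, acid hydrolysis of the silyl enol ether and β-elimination of water move the carbonyl to C-10 and the alkene to C5=C6.

Step 12
Reactants: 17 ring B enone; 18 tris(methylthio)methane
Product: 21 vinyl triflate (10-triflyloxy-5(10)-ene carrying 6β-C(SMe)3), via tris(methylthio)methyllithium 19 (not isolated), via lithium enolate 20 (not isolated)
Conditions: 18, n-BuLi, THF, −78 °C; add 17, −78 °C; then PhNTf2, −78 °C → 0 °C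
Reagents that add atoms: N-phenylbis(trifluoromethanesulfonimide), O=S(=O)(N(c1ccccc1)S(=O)(=O)C(F)(F)F)C(F)(F)F
Why: Conjugate (Michael) addition of the carboxyl-anion equivalent (MeS)3CLi to the cyclopentenone from the convex β face (ring C lies under the α face) sets C-6, and the regiodefined C-10 enolate is trapped as the vinyl triflate.

Step 13
Reactants: 21 vinyl triflate; 22 ethyl 3-iodopropanoate
Product: 24 ethyl ester (10-(2-ethoxycarbonylethyl)-5(10)-ene), via (3-ethoxy-3-oxopropyl)zinc iodide 23 (not isolated)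
Conditions: 22, Zn dust, LiCl, THF, 40 °C; then 21, Pd(PPh3)4 (5 mol %), THF/NMP, 50 °C
Reagents that add atoms: none
Why: Negishi sp2–sp3 cross-coupling of the vinyl triflate with the zinc homoenolate installs C-1 to C-3 and fixes the C5=C10 alkene, the orthothioester being inert.

Step 14
Reactants: 24 ethyl ester; 25 methyl propanoate
Product: 27 β-keto ester (side chain CH2CH2C(=O)CH(CH3)CO2Me on C-10; C-4 epimers), via lithium enolate of methyl propanoate 26 (not isolated)
Conditions: 25 (3 equiv), LiN(i-Pr)2 (3 equiv), THF, −78 °C; add 24, −78 °C → −20 °C; aq. work-up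
Reagents that add atoms: none
Why: Crossed Claisen condensation of the propanoate enolate with the ethyl ester builds the α-methyl β-keto ester (C-3, C-4, C-18, C-19), C-6 staying non-acidic as its orthothioester.

Step 15
Reactants: 27 β-keto ester
Product: 28 β-keto ester S-methyl 7-thioate
Conditions: MeI (10 equiv), CaCO3, MeCN/H2O (4:1), 40 °C
Reagents that add atoms: water, O
Why: Alkylative hydrolysis of the trithioorthoester (S-methylation, loss of Me2S, capture by water) unmasks C-7 as the S-methyl thioester under neutral conditions that spare both alkenes and the β-keto ester.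

Step 16
Reactants: 28 β-keto ester S-methyl 7-thioate
Product: 29 12-O-TBS 3-oxo-19,10-lactone S-methyl 7-thioate
Conditions: Mn(OAc)3·2H2O (2.2 equiv), degassed AcOH, 40 °C
Reagents that add atoms: none
Why: Mn(OAc)3-mediated oxidative free-radical cyclisation (Snider type), in which the C-4 radical of the β-keto ester adds 6-endo to C-5 anti to the 6β-thioester through a chair transition state with the ester axial, and the tertiary C-10 radical is oxidised to the cation and captured by that axial ester carbonyl with loss of methyl acetate, so ring A, the cis-bridged lactone and C-4, C-5 and C-10 are set in one operation.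

Step 17
Reactants: 29 3-oxo-19,10-lactone
Product: 31 2β-hydroxy-3-oxo lactone, via potassium enolate 30 (not isolated)
Conditions: KN(SiMe3)2 (1.1 equiv), THF, −78 °C; then 2-(phenylsulfonyl)-3-phenyloxaziridine, −78 °C; aq. work-up
Reagents that add atoms: 2-(phenylsulfonyl)-3-phenyloxaziridine, O=S(=O)(N1OC1c1ccccc1)c1ccccc1
Why: Davis enolate hydroxylation, in which C-2 is the only enolisable position of the 3-ketone (C-4 is quaternary) and the oxidant approaches from the β face, away from the α lactone bridge, to give the equatorial 2β-alcohol.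

Step 18
Reactants: 31 2β-hydroxy-3-oxo lactone
Product: 32 2β,3β-diol (12-O-TBS, S-methyl 7-thioate)
Conditions: KBH(s-Bu)3 (2.5 equiv), THF, −78 °C; aq. work-up
Reagents that add atoms: none
Why: Bulky-hydride reduction, in which equatorial delivery of hydride to the 3-ketone gives the axial 3β-alcohol cis to the 2β-hydroxyl, as expected for 3-oxogibberellins.

Step 19
Reactants: 32 2β,3β-diol
Product: 34 GA50, via GA50 S-methyl thioester 33 (not isolated)
Conditions: HF·pyridine, THF, 0 °C → rt; then AgNO3 (2 equiv), 2,6-lutidine, THF/H2O (3:1), rt; acidify to pH 3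
Reagents that add atoms: water, O
Why: Fluoride desilylation followed by silver-assisted thioester hydrolysis frees the 7-acid under near-neutral conditions, avoiding base-induced retro-aldol epimerisation at C-3 and lactone opening.

**Compound list**

1 | furfural | O=Cc1ccco1 | starting material
2 | propargyl bromide | C#CCBr | starting material
3 | allenylzinc bromide | C=C=C[Zn]Br | intermediate
4 | (±)-1-(furan-2-yl)but-3-yn-1-ol | OC(CC#C)c1ccco1 | intermediate
5 | (±)-trans-4-hydroxy-5-(prop-2-yn-1-yl)cyclopent-2-en-1-one (one enantiomer drawn) | O=C1C=C[C@H](O)[C@H]1CC#C | intermediate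
6 | (±)-4-hydroxy-2-(prop-2-yn-1-yl)cyclopent-2-en-1-one | O=C1CC(O)C=C1CC#C | intermediate
7 | (R)-4-acetoxy-2-(prop-2-yn-1-yl)cyclopent-2-en-1-one | C#CCC1=C[C@H](OC(C)=O)CC1=O | intermediate
8 | methyl vinyl ketone | CC(=O)C=C | starting material
9 | 2-(tert-butyldimethylsilyloxy)buta-1,3-diene | C=CC(=C)O[Si](C)(C)C(C)(C)C | intermediate
10 | cis-fused rings B/C adduct: 10β-acetoxy-8-propargyl-12-(TBS-oxy)-12-en-6-one, H-9β (3-acetoxy-5-(TBS-oxy)-7a-propargyl-2,3,3a,4,7,7a-hexahydroinden-1-one, cis-fused, OAc cis to H-3a) | C#CC[C@]23CC=C(O[Si](C)(C)C(C)(C)C)C[C@H]2[C@H](OC(C)=O)CC3=O | intermediate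
11 | tricyclic keto acetate (rings B/C/D): 10β-acetoxy-16-methylene-6,12-dione | C=C1C[C@]23C[C@H]1C(=O)C[C@H]2[C@H](OC(C)=O)CC3=O | intermediate
12 | 10β-hydroxy-16-methylene-6,12-dione | C=C1C[C@]23C[C@H]1C(=O)C[C@H]2[C@H](O)CC3=O | intermediate
13 | 16-methylene-6,10,12-trione (ring B 1,3-dione, mostly enolised) | C=C1C[C@]23C[C@H]1C(=O)C[C@H]2C(=O)CC3=O | intermediate
14 | (12R)-12-hydroxy-16-methylene-6,10-dione (12-OH equatorial, on the side of the C-15/C-16 bridge) | C=C1C[C@]23C[C@H]1[C@H](O)C[C@H]2C(=O)CC3=O | intermediate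
15 | 12-O-TBS 10-(TBS-oxy)-5(10)-en-6-one (vinylogous silyl ester) | C=C1C[C@]23C[C@H]1[C@H](O[Si](C)(C)C(C)(C)C)C[C@H]2C(O[Si](C)(C)C(C)(C)C)=CC3=O | intermediate
16 | 12-O-TBS 10-(TBS-oxy)-5(10)-en-6-ol (C-6 epimers) | C=C1C[C@]23C[C@H]1[C@H](O[Si](C)(C)C(C)(C)C)C[C@H]2C(O[Si](C)(C)C(C)(C)C)=CC3O | intermediate
17 | 12-O-TBS 5-en-10-one (ring B enone) | C=C1C[C@]23C[C@H]1[C@H](O[Si](C)(C)C(C)(C)C)C[C@H]2C(=O)C=C3 | intermediate
18 | tris(methylthio)methane | CSC(SC)SC | starting material
19 | tris(methylthio)methyllithium | [Li]C(SC)(SC)SC | intermediate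
20 | lithium 5(10)-en-10-olate carrying 6β-C(SMe)3 and 12-O-TBS | C=C1C[C@]23C[C@H]1[C@H](O[Si](C)(C)C(C)(C)C)C[C@H]2C(O[Li])=C[C@@H]3C(SC)(SC)SC | intermediate
21 | vinyl triflate: 10-triflyloxy-5(10)-ene with 6β-tris(methylthio)methyl and 12-O-TBS | C=C1C[C@]23C[C@H]1[C@H](O[Si](C)(C)C(C)(C)C)C[C@H]2C(OS(=O)(=O)C(F)(F)F)=C[C@@H]3C(SC)(SC)SC | intermediate
22 | ethyl 3-iodopropanoate | CCOC(=O)CCI | starting material
23 | (3-ethoxy-3-oxopropyl)zinc iodide | CCOC(=O)CC[Zn]I | intermediate
24 | ethyl ester: 10-(2-ethoxycarbonylethyl)-5(10)-ene with 6β-C(SMe)3 and 12-O-TBS | C=C1C[C@]23C[C@H]1[C@H](O[Si](C)(C)C(C)(C)C)C[C@H]2C(CCC(=O)OCC)=C[C@@H]3C(SC)(SC)SC | intermediate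
25 | methyl propanoate | CCC(=O)OC | starting material
26 | lithium enolate of methyl propanoate | CC=C(OC)O[Li] | intermediate
27 | β-keto ester: 10-[4-(methoxycarbonyl)-3-oxopentyl]-5(10)-ene with 6β-C(SMe)3 and 12-O-TBS (C-4 epimers) | C=C1C[C@]23C[C@H]1[C@H](O[Si](C)(C)C(C)(C)C)C[C@H]2C(CCC(=O)C(C)C(=O)OC)=C[C@@H]3C(SC)(SC)SC | intermediate
28 | the same β-keto ester with C-7 as 6β-C(=O)SMe (S-methyl thioester) | C=C1C[C@]23C[C@H]1[C@H](O[Si](C)(C)C(C)(C)C)C[C@H]2C(CCC(=O)C(C)C(=O)OC)=C[C@@H]3C(=O)SC | intermediate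
29 | 12-O-TBS 3-oxo-19,10-lactone S-methyl 7-thioate (4α-lactone carbonyl, 5β-H, 10α-O) | C=C1C[C@]23C[C@H]1[C@H](O[Si](C)(C)C(C)(C)C)C[C@H]2[C@@]12CCC(=O)[C@@](C)(C(=O)O1)[C@H]2[C@@H]3C(=O)SC | intermediate
30 | potassium 2-en-3-olate of 29 | C=C1C[C@]23C[C@H]1[C@H](O[Si](C)(C)C(C)(C)C)C[C@H]2[C@@]12CC=C(O[K])[C@@](C)(C(=O)O1)[C@H]2[C@@H]3C(=O)SC | intermediate
31 | 12-O-TBS 2β-hydroxy-3-oxo-19,10-lactone S-methyl 7-thioate | C=C1C[C@]23C[C@H]1[C@H](O[Si](C)(C)C(C)(C)C)C[C@H]2[C@@]12C[C@H](O)C(=O)[C@@](C)(C(=O)O1)[C@H]2[C@@H]3C(=O)SC | intermediate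
32 | 12-O-TBS 2β,3β-dihydroxy-19,10-lactone S-methyl 7-thioate | C=C1C[C@]23C[C@H]1[C@H](O[Si](C)(C)C(C)(C)C)C[C@H]2[C@@]12C[C@H](O)[C@H](O)[C@@](C)(C(=O)O1)[C@H]2[C@@H]3C(=O)SC | intermediate
33 | GA50 S-methyl thioester | C=C1C[C@]23C[C@H]1[C@H](O)C[C@H]2[C@@]12C[C@H](O)[C@H](O)[C@@](C)(C(=O)O1)[C@H]2[C@@H]3C(=O)SC | intermediate
34 | GA50 | C=C1C[C@]23C[C@H]1[C@H](O)C[C@H]2[C@@]12C[C@H](O)[C@H](O)[C@@](C)(C(=O)O1)[C@H]2[C@@H]3C(=O)O | target

**Totals**

Total step count: 19. Longest linear sequence: 18 (steps 1–3 and 5–19; step 4 is a one-step branch).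

**Steps most likely to fail and fallbacks** (12, 14 and 16; step 16 carries the highest risk)

Step 12: the bulky thio-carbanion may add sluggishly, or with poor facial selectivity, next to quaternary C-8. The fallback sets out from 17 and returns at 21. The carboxyl carbon is brought in as a smaller formyl-anion equivalent and the third sulfur is added afterwards. Bis(methylthio)methane with n-BuLi gives bis(methylthio)methyllithium F1, which adds 1,4 to 17 in THF/HMPA at −78 °C. Trapping with TBSCl gives the 6β-[bis(methylthio)methyl] silyl enol ether F2. Metalation of the dithioacetal C–H (n-BuLi, TMEDA, −30 °C) and quenching with MeSSMe gives the 6β-[tris(methylthio)methyl] silyl enol ether F3. CsF and PhNTf2 in DME then convert the silyl enol ether regiospecifically into triflate 21.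

Step 14: the crossed Claisen may be spoiled by propanoate self-condensation or by enolisation of 24. The fallback sets out from 21 and returns at 27, making the keto ester by aldehyde homologation instead of ester condensation. Triflate 21 is coupled (Pd(PPh3)4, THF) with [2-(1,3-dioxolan-2-yl)ethyl]zinc bromide F4, made from 2-(2-bromoethyl)-1,3-dioxolane and Zn, to give the dioxolane F5. PPTS in wet acetone frees the aldehyde F6 while the orthothioester and TBS ether survive. Roskamp homologation with methyl 2-diazopropanoate (SnCl2, CH2Cl2) gives 27.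

Step 16: the C-10 cation may lose a proton to give alkenes instead of lactonising, or the radical may attack the β face. The fallback sets out from 28 and returns at 29. It makes the same C4–C5 bond by bromine-atom-transfer radical cyclisation and closes the lactone in a separate ionic step. NBS with Mg(ClO4)2 (cat.) in MeCN at 0 °C gives the 4-bromo β-keto ester F7. Et3B/O2 with Mg(ClO4)2 in toluene at −78 °C effects 6-endo atom-transfer cyclisation to the C-10 tertiary bromide F8. AgOTf with 2,6-di-tert-butylpyridine in CH2Cl2 ionises the bromide, and the axial ester closes the lactone with loss of its methyl group to give 29.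

**Further compounds**

F1 | step 12 | bis(methylthio)methyllithium | [Li]C(SC)SC
F2 | step 12 | 12-O-TBS 10-(TBS-oxy)-5(10)-ene with 6β-bis(methylthio)methyl | C=C1C[C@]23C[C@H]1[C@H](O[Si](C)(C)C(C)(C)C)C[C@H]2C(O[Si](C)(C)C(C)(C)C)=C[C@@H]3C(SC)SC
F3 | step 12 | 12-O-TBS 10-(TBS-oxy)-5(10)-ene with 6β-tris(methylthio)methyl | C=C1C[C@]23C[C@H]1[C@H](O[Si](C)(C)C(C)(C)C)C[C@H]2C(O[Si](C)(C)C(C)(C)C)=C[C@@H]3C(SC)(SC)SC
F4 | step 14 | [2-(1,3-dioxolan-2-yl)ethyl]zinc bromide | Br[Zn]CCC1OCCO1
F5 | step 14 | 10-[2-(1,3-dioxolan-2-yl)ethyl]-5(10)-ene with 6β-C(SMe)3 and 12-O-TBS | C=C1C[C@]23C[C@H]1[C@H](O[Si](C)(C)C(C)(C)C)C[C@H]2C(CCC4OCCO4)=C[C@@H]3C(SC)(SC)SC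
F6 | step 14 | 10-(3-oxopropyl)-5(10)-ene with 6β-C(SMe)3 and 12-O-TBS (aldehyde) | C=C1C[C@]23C[C@H]1[C@H](O[Si](C)(C)C(C)(C)C)C[C@H]2C(CCC=O)=C[C@@H]3C(SC)(SC)SC
F7 | step 16 | 4-bromo derivative of 28 (C-4 epimers) | C=C1C[C@]23C[C@H]1[C@H](O[Si](C)(C)C(C)(C)C)C[C@H]2C(CCC(=O)C(C)(Br)C(=O)OC)=C[C@@H]3C(=O)SC
F8 | step 16 | 10-bromo-3-oxo ring A keto ester (methyl 19-oate, S-methyl 7-thioate, 12-O-TBS; C-10 epimers) | C=C1C[C@]23C[C@H]1[C@H](O[Si](C)(C)C(C)(C)C)C[C@H]2C4(Br)CCC(=O)[C@@](C)(C(=O)OC)[C@H]4[C@@H]3C(=O)SC
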